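The route rests on a [4+2] disconnection of ring B (C5, C6, C7, C8, C9, C10; drimane numbering). A thermal intramolecular Diels–Alder reaction of a vinylallene (C5=C6–C7=C8=C12) with the C9=C10 bond of a butenolide forms C5–C10 and C8–C9, and with them rings A and B and the stereocentres C5, C9 and C10, in one operation. The step exploits the 1,3-relationship of C1 and C11 across quaternary C10: a temporary C1–O–C11(=O) lactone locks and activates the dienophile, relays the single stereocentre C1, and is later expelled to unveil the ring A enone. The precursor is an acyclic trienone carrying a 4-methylbutenolide.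

Key step: step 7

Remark: drimane numbering is used for the core throughout (ring A: C1–C5, C10; ring B: C5–C10; C11 on C9, C12 on C8, two methyl groups on C4, one on C10).
Remark: the target is taken as the (5S,9S,10R) enantiomer written in the SMILES, with the C10 methyl anti to both H5 and the C9 CH2OAr group.

Step 1
Reactants: 1 3-methylbut-2-en-1-ylmagnesium chloride (prenylmagnesium chloride, commercial THF solution); 2 acetic anhydride
Product: 3 3,3-dimethylpent-4-en-2-one
Conditions: 1 added to 2 (3 equiv), THF, −78 °C; aq. NH4Cl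
Reagents that add atoms: none
Why: Allylic Grignard reagents acylate at the γ-carbon through a cyclic SE2′ transition state, so inverse addition to excess anhydride at −78 °C (γ-selective acylation of a prenyl Grignard reagent) should give the α,α-dimethyl β,γ-unsaturated methyl ketone with the C4 quaternary centre and stop at the ketone.

Step 2
Reactants: 3 3,3-dimethylpent-4-en-2-one
Product: 5 2,2-dimethyl-3-oxobutanal, via secondary ozonide 4 (not isolated)
Conditions: O3, CH2Cl2, −78 °C; then Me2S, −78 °C → rt
Reagents that add atoms: ozone, [O-][O+]=O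
Why: Ozonolysis with reductive work-up cleaves the only alkene to the aldehyde that becomes C5, and the product cannot enolise between its two carbonyl groups, so no aldol chemistry interferes.

Step 3
Reactants: 5 2,2-dimethyl-3-oxobutanal
Product: 6 (4E)-5-iodo-3,3-dimethylpent-4-en-2-one
Conditions: CrCl2 (6 equiv), CHI3 (2 equiv), THF, 0 °C
Reagents that add atoms: iodoform, IC(I)I
Why: The Takai iodoolefination (gem-dichromium reagent from CHI3 and CrCl2) reacts with aldehydes far faster than with ketones and gives (E)-vinyl iodides from α-branched aldehydes, which sets the C5=C6 geometry.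

Step 4
Reactants: 6 (4E)-5-iodo-3,3-dimethylpent-4-en-2-one; 7 tributyl(propa-1,2-dien-1-yl)stannane
Product: 8 (4E)-3,3-dimethylocta-4,6,7-trien-2-one
Conditions: Pd2(dba)3 (cat.), AsPh3, DMF, 40 °C
Reagents that add atoms: none
Why: Stille coupling transfers the allenyl group from tin with retention of the vinyl iodide geometry, giving the (E)-vinylallene that serves as the 4π unit C5=C6–C7=C8 with C12 as the allene terminus, and the neutral conditions leave the methyl ketone alone.

Step 5
Reactants: 9 5-hydroxy-4-methylfuran-2(5H)-one
Product: 10 methyl (2Z)-3-methyl-4-oxobut-2-enoate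
Conditions: K2CO3, MeI, DMF, 0 °C → rt
Reagents that add atoms: methyl iodide, CI
Why: Under carbonate the pseudo-acid exists as the ring-opened (Z)-formyl carboxylate, whose O-alkylation (carboxylate SN2 on MeI) should give the open-chain ester with the Z geometry inherited from the ring, so that C1 and C11 are cis.

Step 6
Reactants: 8 (4E)-3,3-dimethylocta-4,6,7-trien-2-one; 10 methyl (2Z)-3-methyl-4-oxobut-2-enoate
Product: 13 (5R)-5-[(4E)-3,3-dimethyl-2-oxoocta-4,6,7-trien-1-yl]-4-methylfuran-2(5H)-one, via enol borinate 11 (not isolated), via hydroxy ester 12 (not isolated)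
Conditions: (−)-Ipc2BCl, Et3N, Et2O, 0 °C; 10, −78 → −20 °C; H2O2, MeOH, pH 7 buffer, 0 °C; PPTS (cat.), CH2Cl2, rt
Reagents that add atoms: none
Why: In this Paterson boron aldol the ketone enolises only at its methyl group (C2) and the isopinocampheyl ligands direct the enol borinate to one face of aldehyde C1 (re face expected for the (−)-reagent, giving 4R in 12 and 5R in 13; the antipodal reagent is used should the sense be opposite on this enal), and the cis ester then captures the new carbinol as the butenolide.

Step 7
Reactants: 13 (5R)-5-[(4E)-3,3-dimethyl-2-oxoocta-4,6,7-trien-1-yl]-4-methylfuran-2(5H)-one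
Product: 14 (1R,5S,9S,10R)-3-oxodrima-6,8(12)-dien-11,1-olide (1-hydroxy-3-oxodrima-6,8(12)-dien-11-oic acid 1,11-lactone)
Conditions: toluene (0.01 M), BHT (cat.), 70 °C
Reagents that add atoms: none
Why: A concerted, suprafacial [4+2] cycloaddition joins the vinylallene termini C5 and C8 to C10 and C9 of the butenolide, the closest known reaction types being the type 1 intramolecular Diels–Alder reactions of vinylallenes and of butenolide dienophiles. Ring B closes as the six-membered cycloadduct ring and ring A as the six-membered ring of the four-atom tether (C1–C2–C3–C4), both in the same step. C9 and C10 are set relative to each other by suprafacial addition to the ring-locked Z-alkene, so that C1 and C11 stay cis and the C10 methyl ends anti to C11, and their absolute sense is set by stereocentre C1, because the tether can deliver the diene only to the butenolide face that carries C2. C5 is set by the exo mode (lactone turned away from the diene, C10 methyl under C6), which gives the trans A/B fusion with H5 anti to the C10 methyl. The step needs exo over endo selectivity, secured by the rigid butenolide that holds C2 perpendicular to the dienophile plane so that the endo mode would drive C2 into C6, and it needs the vinyl and proximal allene bonds to act as the 4π unit, secured by the short tether; C8 becomes sp2, so no stereocentre arises there. The sp-hybridised C8 and the release of allene strain should make the diene reactive enough to form the bond between C5 and quaternary C10 below 100 °C, before the β-acyloxy ketone can eliminate.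

Step 8
Reactants: 14 (1R,5S,9S,10R)-3-oxodrima-6,8(12)-dien-11,1-olide
Product: 15 (1R,5S,9S,10R)-3-oxodrim-7-en-11,1-olide
Conditions: Et3SiH (5 equiv), CF3CO2H, CH2Cl2, −20 → 0 °C
Reagents that add atoms: none
Why: Ionic hydrogenation (Kursanov–Parnes): protonation at the exocyclic C12 gives the tertiary allyl cation C8–C7–C6 and the silane delivers hydride to its less hindered secondary terminus C6, which should leave the trisubstituted C7=C8 alkene with C12 as methyl, no stereocentre being formed and C9 being held by the lactone bridge.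

Step 9
Reactants: 15 (1R,5S,9S,10R)-3-oxodrim-7-en-11,1-olide
Product: 16 (5S,9S,10R)-3-oxodrima-1,7-dien-11-oic acid
Conditions: DBU (1.5 equiv), CH2Cl2, rt; then aq. HCl
Reagents that add atoms: none
Why: E1cB elimination: DBU enolises the C3 ketone at C2, the only enolisable position, and the axial C1 carboxylate, aligned with the enolate π-system, is expelled irreversibly, which unveils the C1=C2–C3=O enone of ring A and frees C11 as the acid without touching C5, C9 or C10.

Step 10
Reactants: 16 (5S,9S,10R)-3-oxodrima-1,7-dien-11-oic acid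
Product: 17 (3R,5S,9S,10R)-drima-1,7-diene-3,11-diol
Conditions: LiAlH4, THF, 0 °C → reflux; water work-up
Reagents that add atoms: none
Why: LiAlH4 reduces the carboxylate to the primary alcohol and the hindered enone in the 1,2-sense (hydride from the face opposite the axial C4 and C10 methyl groups, giving mainly the 3R allylic alcohol; its C3 epimer converges in step 12), which also removes the enone as an acceptor for the C11 alkoxide.

Step 11
Reactants: 17 (3R,5S,9S,10R)-drima-1,7-diene-3,11-diol; 18 isofraxidin (7-hydroxy-6,8-dimethoxy-2H-chromen-2-one)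
Product: 19 7-{[(3R,5S,9S,10R)-3-hydroxydrima-1,7-dien-11-yl]oxy}-6,8-dimethoxy-2H-chromen-2-one
Conditions: PPh3, DIAD, THF, 0 °C → rt
Reagents that add atoms: none
Why: Mitsunobu etherification: the acidic phenol (pKa about 8) protonates the betaine and displaces the oxyphosphonium of the primary C11 alcohol at a CH2 group, so no stereocentre is involved, while the secondary allylic alcohol, flanked by quaternary C4, should not react.

Step 12
Reactants: 19 7-{[(3R,5S,9S,10R)-3-hydroxydrima-1,7-dien-11-yl]oxy}-6,8-dimethoxy-2H-chromen-2-one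
Product: 20 7-{[(5S,9S,10R)-3-oxodrima-1,7-dien-11-yl]oxy}-6,8-dimethoxy-2H-chromen-2-one (target)
Conditions: MnO2, CH2Cl2, rt
Reagents that add atoms: none
Why: MnO2 oxidises allylic alcohols selectively, so both C3 epimers should converge on the enone while the aryl ether, the coumarin and the C7=C8 alkene are untouched.

Compound list
1 | 3-methylbut-2-en-1-ylmagnesium chloride | CC(C)=CC[Mg]Cl | starting material
2 | acetic anhydride | CC(=O)OC(C)=O | starting material
3 | 3,3-dimethylpent-4-en-2-one | CC(=O)C(C)(C)C=C | intermediate
4 | 3-(2-methyl-3-oxobutan-2-yl)-1,2,4-trioxolane (secondary ozonide, racemic) | CC(=O)C(C)(C)C1OCOO1 | intermediate (not isolated)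
5 | 2,2-dimethyl-3-oxobutanal | CC(=O)C(C)(C)C=O | intermediate
6 | (4E)-5-iodo-3,3-dimethylpent-4-en-2-one | CC(=O)C(C)(C)/C=C/I | intermediate
7 | tributyl(propa-1,2-dien-1-yl)stannane | C=C=C[Sn](CCCC)(CCCC)CCCC | starting material
8 | (4E)-3,3-dimethylocta-4,6,7-trien-2-one | CC(=O)C(C)(C)/C=C/C=C=C | intermediate
9 | 5-hydroxy-4-methylfuran-2(5H)-one (racemic lactol) | CC1=CC(=O)OC1O | starting material
10 | methyl (2Z)-3-methyl-4-oxobut-2-enoate | COC(=O)/C=C(/C)C=O | intermediate
11 | (4E)-3,3-dimethylocta-1,4,6,7-tetraen-2-yl bis[(1R,2S,3R,5R)-isopinocampheyl]borinate | C=C(OB([C@@H]1C[C@@H]2C[C@H]([C@H]1C)C2(C)C)[C@@H]1C[C@@H]2C[C@H]([C@H]1C)C2(C)C)C(C)(C)/C=C/C=C=C | intermediate (not isolated)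
12 | methyl (2Z,4R,8E)-4-hydroxy-3,7,7-trimethyl-6-oxododeca-2,8,10,11-tetraenoate | COC(=O)/C=C(/C)[C@H](O)CC(=O)C(C)(C)/C=C/C=C=C | intermediate (not isolated)
13 | (5R)-5-[(4E)-3,3-dimethyl-2-oxoocta-4,6,7-trien-1-yl]-4-methylfuran-2(5H)-one | CC1=CC(=O)O[C@@H]1CC(=O)C(C)(C)/C=C/C=C=C | intermediate
14 | (1R,5S,9S,10R)-3-oxodrima-6,8(12)-dien-11,1-olide | O=C1O[C@@H]2CC(=O)C(C)(C)[C@H]3C=CC(=C)[C@H]1[C@]23C | intermediate
15 | (1R,5S,9S,10R)-3-oxodrim-7-en-11,1-olide | O=C1O[C@@H]2CC(=O)C(C)(C)[C@H]3CC=C(C)[C@H]1[C@]23C | intermediate
16 | (5S,9S,10R)-3-oxodrima-1,7-dien-11-oic acid | OC(=O)[C@H]1C(C)=CC[C@@H]2C(C)(C)C(=O)C=C[C@]21C | intermediate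
17 | (3R,5S,9S,10R)-drima-1,7-diene-3,11-diol (expected major C3 epimer) | OC[C@H]1C(C)=CC[C@@H]2C(C)(C)[C@H](O)C=C[C@]21C | intermediate
18 | isofraxidin (7-hydroxy-6,8-dimethoxy-2H-chromen-2-one) | COc1cc2ccc(=O)oc2c(OC)c1O | starting material
19 | 7-{[(3R,5S,9S,10R)-3-hydroxydrima-1,7-dien-11-yl]oxy}-6,8-dimethoxy-2H-chromen-2-one | COc1cc2ccc(=O)oc2c(OC)c1OC[C@H]1C(C)=CC[C@@H]2C(C)(C)[C@H](O)C=C[C@]21C | intermediate
20 | 7-{[(5S,9S,10R)-3-oxodrima-1,7-dien-11-yl]oxy}-6,8-dimethoxy-2H-chromen-2-one | COc1cc2ccc(=O)oc2c(OC)c1OC[C@H]1C(C)=CC[C@@H]2C(C)(C)C(=O)C=C[C@]21C | target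

Total step count: 12. Longest linear sequence: 11 steps (steps 1–4 and 6–12; step 5 is a one-step branch).

Steps most likely to fail

Step 7. The cycloaddition may pass through the endo mode (lactone under the diene) and give the cis-fused A/B isomer, or the β-acyloxy ketone may open by elimination before it cyclises. The fallback sets out from 13 and returns at 14. The C3 ketone is reduced (NaBH4, CeCl3, MeOH, −78 °C) to (5R)-5-[(4E)-2-hydroxy-3,3-dimethylocta-4,6,7-trien-1-yl]-4-methylfuran-2(5H)-one F1, which is silylated (TBSOTf, 2,6-lutidine) to its tert-butyldimethylsilyl ether F2. C3 is then sp3 and cannot enolise, and its bulky silyloxy group adds to the steric cost of the endo mode, in which C2 and C3 are pressed against the diene. Heating in toluene should give 3-(tert-butyldimethylsilyloxy)drima-6,8(12)-dien-11,1-olide F3 (ring stereocentres as in 14). HF·pyridine frees 3-hydroxydrima-6,8(12)-dien-11,1-olide F4, and Dess–Martin periodinane restores the ketone of 14.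

Step 8. The ionic hydrogenation may over-reduce the new trisubstituted alkene, deliver hydride to C8, or lose H5 from the allyl cation and scramble C5. The fallback sets out from 14 and returns at 17. The diene is carried on: DBU opens 14 to (5S,9S,10R)-3-oxodrima-1,6,8(12)-trien-11-oic acid F5, and LiAlH4 gives (3R,5S,9S,10R)-drima-1,6,8(12)-triene-3,11-diol F6. Lithium in NH3/THF with t-BuOH at −78 °C (dissolving-metal 1,4-reduction of the conjugated diene, the allyl anion being protonated at the less substituted C6) should then give 17; the alkoxides and the isolated C1=C2 alkene are inert under these conditions.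

Step 11. Displacement at the β-branched, axial C11 by the di-ortho-substituted phenol may be too slow under Mitsunobu conditions, so that alkylation of the hydrazide or elimination takes over. The fallback sets out from 17 and returns at 19. The primary alcohol alone is converted (I2, PPh3, imidazole) into (3R,5S,9S,10R)-11-iododrima-1,7-dien-3-ol F7, and the caesium phenoxide of 18 (Cs2CO3, DMF, 60 °C) is alkylated by F7 in a Williamson etherification to give 19.

Further compounds
F1 | step 7 | (5R)-5-[(4E)-2-hydroxy-3,3-dimethylocta-4,6,7-trien-1-yl]-4-methylfuran-2(5H)-one (both carbinol epimers) | CC1=CC(=O)O[C@@H]1CC(O)C(C)(C)/C=C/C=C=C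
F2 | step 7 | (5R)-5-[(4E)-2-(tert-butyldimethylsilyloxy)-3,3-dimethylocta-4,6,7-trien-1-yl]-4-methylfuran-2(5H)-one (both epimers) | CC1=CC(=O)O[C@@H]1CC(O[Si](C)(C)C(C)(C)C)C(C)(C)/C=C/C=C=C
F3 | step 7 | 3-(tert-butyldimethylsilyloxy)drima-6,8(12)-dien-11,1-olide (ring stereocentres as in 14, both C3 epimers) | O=C1O[C@@H]2CC(O[Si](C)(C)C(C)(C)C)C(C)(C)[C@H]3C=CC(=C)[C@H]1[C@]23C
F4 | step 7 | 3-hydroxydrima-6,8(12)-dien-11,1-olide (ring stereocentres as in 14, both C3 epimers) | O=C1O[C@@H]2CC(O)C(C)(C)[C@H]3C=CC(=C)[C@H]1[C@]23C
F5 | step 8 | (5S,9S,10R)-3-oxodrima-1,6,8(12)-trien-11-oic acid | OC(=O)[C@H]1C(=C)C=C[C@@H]2C(C)(C)C(=O)C=C[C@]21C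
F6 | step 8 | (3R,5S,9S,10R)-drima-1,6,8(12)-triene-3,11-diol | OC[C@H]1C(=C)C=C[C@@H]2C(C)(C)[C@H](O)C=C[C@]21C
F7 | step 11 | (3R,5S,9S,10R)-11-iododrima-1,7-dien-3-ol | IC[C@H]1C(C)=CC[C@@H]2C(C)(C)[C@H](O)C=C[C@]21C
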